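**Retrosynthetic overview**
- The target is opened at C7–C8 and at the lactone C–O bond: one enantioselective chromium-catalysed 2-(alkoxycarbonyl)allylation of an acyclic C8 aldehyde / C13 allylic bromide closes the ten-membered carbocycle, and the new alkoxide closes the γ-lactone in the same flask; both ring stereocentres are set there.
- The cyclisation substrate comes from cross-metathesis of a terminal allyl group with methyl 2-(bromomethyl)acrylate (C7=C11) and unmasking of a dioxolane at C8.
- C1=C10 (E, C14 cis to H1) comes from a Wittig reaction of a C1 aldehyde with a formyl-stabilised ylide, then Luche reduction to the C14 alcohol.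
- C4=C5 (C15 cis to C6) comes from copper-catalysed anti-carbomagnesiation of propargyl alcohol with allyl trapping; the free C15–OH is esterified at once with the (R)-chlorohydrin acid, made from the commercial (R)-bromo acid.
- Ring order: ten-membered carbocycle first, γ-lactone directly after in the same operation; no carbocycle or lactone exists before the last step.

Atom labels C1–C15 are germacrane numbers of the target: lactone C12(=O)–O–C8, exocyclic methylene C13 on C11, C14 = hydroxymethyl carbon on C10, C15 = acyloxymethyl carbon on C4.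

Assumption: the ligand enantiomer in step 10 is the one that delivers the ring with the (7R,8S) configuration.

**Route**

Step 1
Reactants: 1 prop-2-yn-1-ol; 2 2-(2-bromoethyl)-1,3-dioxolane; 3 allyl bromide
Product: 6 (2Z)-2-[2-(1,3-dioxolan-2-yl)ethyl]hexa-2,5-dien-1-ol, via Grignard reagent 4 (not isolated), via alkenylmagnesium alkoxide 5 (not isolated)
Conditions: 2 (2.6 equiv), Mg, THF, 25–30 °C; then 1, CuI (10 mol %), THF, −10 → 25 °C, 14 h; then 3 (3 equiv), −20 → 25 °C; aq. NH4Cl work-up
Reagents that add atoms: none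
Why: Copper-catalysed anti-carbomagnesiation of the propargylic alkoxide (Duboudin–Jousseaume reaction) puts the alkyl group on C4 and magnesium on C5 cis to the CH2O group through a five-membered chelate, and copper-mediated allylation of that alkenylmagnesium goes with retention, so C15 and C6 end up cis (2Z) as in the target.

Step 2
Reactants: 7 (2R)-3-bromo-2-hydroxy-2-methylpropanoic acid
Product: 9 (2R)-3-chloro-2-hydroxy-2-methylpropanoic acid, via sodium (2S)-2-methyloxirane-2-carboxylate 8 (not isolated)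
Conditions: NaOH (2.1 equiv), H2O, 0 → 25 °C; then conc. aq. HCl, LiCl, 0 → 25 °C
Reagents that add atoms: hydrogen chloride, Cl
Why: Intramolecular Williamson closure gives the glycidate and chloride then opens it by SN2 attack at the unsubstituted CH2, so the quaternary stereocentre is never touched and the (R) descriptor returns because CH2Cl outranks CO2H just as CH2Br did.

Step 3
Reactants: 6 (2Z)-2-[2-(1,3-dioxolan-2-yl)ethyl]hexa-2,5-dien-1-ol; 9 (2R)-3-chloro-2-hydroxy-2-methylpropanoic acid
Product: 10 (2Z)-2-[2-(1,3-dioxolan-2-yl)ethyl]hexa-2,5-dien-1-yl (2R)-3-chloro-2-hydroxy-2-methylpropanoate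
Conditions: EDC·HCl (1.3 equiv), DMAP (0.1 equiv), CH2Cl2, 0 → 25 °C
Reagents that add atoms: none
Why: Steglich esterification of the unhindered primary allylic alcohol, in which the tertiary hydroxyl of 9 is too hindered to compete and the stereocentre is not involved.

Step 4
Reactants: 10 (2Z)-2-[2-(1,3-dioxolan-2-yl)ethyl]hexa-2,5-dien-1-yl (2R)-3-chloro-2-hydroxy-2-methylpropanoate
Product: 11 (2Z)-2-(3-oxopropyl)hexa-2,5-dien-1-yl (2R)-3-chloro-2-hydroxy-2-methylpropanoate
Conditions: 2 M aq. HCl–THF (1:3), 25 °C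
Reagents that add atoms: water, O
Why: Acid-catalysed acetal hydrolysis frees the C1 aldehyde, while the ester, the chlorohydrin and the skipped diene are stable to dilute aqueous acid at 25 °C.

Step 5
Reactants: 12 [2-(1,3-dioxolan-2-yl)ethyl]triphenylphosphonium bromide; 13 ethyl formate
Product: 15 3-(1,3-dioxolan-2-yl)-2-(triphenyl-λ5-phosphanylidene)propanal, via ylide 14 (not isolated)
Conditions: KOtBu (1.1 equiv), THF, 0 °C; then 13 (1.5 equiv), 0 → 25 °C
Reagents that add atoms: none
Why: Deprotonation gives the non-stabilised ylide, which is C-formylated by the formate ester (acylation of a phosphorus ylide), and the expelled ethoxide deprotonates the formylphosphonium to the isolable formyl-stabilised ylide.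

Step 6
Reactants: 11 (2Z)-2-(3-oxopropyl)hexa-2,5-dien-1-yl (2R)-3-chloro-2-hydroxy-2-methylpropanoate; 15 3-(1,3-dioxolan-2-yl)-2-(triphenyl-λ5-phosphanylidene)propanal
Product: 16 (2Z)-2-[(3E)-5-(1,3-dioxolan-2-yl)-4-formylpent-3-en-1-yl]hexa-2,5-dien-1-yl (2R)-3-chloro-2-hydroxy-2-methylpropanoate
Conditions: toluene, 90 °C, 24 h
Reagents that add atoms: none
Why: Wittig olefination with an α-substituted, formyl-stabilised ylide gives the (E)-2-substituted enal (CHO trans to the C2 chain), which sets the C1=C10 geometry of the target, and the less electrophilic product enal does not react further.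

Step 7
Reactants: 16 (2Z)-2-[(3E)-5-(1,3-dioxolan-2-yl)-4-formylpent-3-en-1-yl]hexa-2,5-dien-1-yl (2R)-3-chloro-2-hydroxy-2-methylpropanoate
Product: 17 (2Z)-2-[(3E)-5-(1,3-dioxolan-2-yl)-4-(hydroxymethyl)pent-3-en-1-yl]hexa-2,5-dien-1-yl (2R)-3-chloro-2-hydroxy-2-methylpropanoate
Conditions: NaBH4 (1.0 equiv), CeCl3·7H2O (1.1 equiv), MeOH, −40 °C, 15 min
Reagents that add atoms: none
Why: Luche 1,2-reduction takes the conjugated aldehyde to the C14 allylic alcohol within minutes at −40 °C, far faster than either ester reacts, and leaves the olefin geometry untouched.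

Step 8
Reactants: 17 (2Z)-2-[(3E)-5-(1,3-dioxolan-2-yl)-4-(hydroxymethyl)pent-3-en-1-yl]hexa-2,5-dien-1-yl (2R)-3-chloro-2-hydroxy-2-methylpropanoate; 18 methyl 2-(bromomethyl)prop-2-enoate
Product: 19 methyl (2Z,5Z,9E)-2-(bromomethyl)-6-({[(2R)-3-chloro-2-hydroxy-2-methylpropanoyl]oxy}methyl)-11-(1,3-dioxolan-2-yl)-10-(hydroxymethyl)undeca-2,5,9-trienoate
Conditions: 18 (6 equiv), second-generation Hoveyda–Grubbs catalyst RuCl2(H2IMes)(=CH-C6H4-2-OiPr) (7 mol %), 1,4-benzoquinone (15 mol %), CH2Cl2, 40 °C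
Reagents that add atoms: none
Why: Olefin cross-metathesis between the terminal (type-one) olefin and a 1,1-disubstituted acrylate is driven by loss of ethene, the trisubstituted olefins are inert, and the enoate forms with the chain trans to the ester (2Z), a geometry that is erased later at the allylchromium stage.

Step 9
Reactants: 19 methyl (2Z,5Z,9E)-2-(bromomethyl)-6-({[(2R)-3-chloro-2-hydroxy-2-methylpropanoyl]oxy}methyl)-11-(1,3-dioxolan-2-yl)-10-(hydroxymethyl)undeca-2,5,9-trienoate
Product: 20 methyl (2Z,5Z,9E)-2-(bromomethyl)-6-[({(2R)-3-chloro-2-methyl-2-[(triethylsilyl)oxy]propanoyl}oxy)methyl]-12-oxo-10-{[(triethylsilyl)oxy]methyl}dodeca-2,5,9-trienoate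
Conditions: TESOTf (4.5 equiv), 2,4,6-collidine (7 equiv), CH2Cl2, 0 °C; then H2O, 0 → 25 °C; used at once
Reagents that add atoms: triethylsilyl trifluoromethanesulfonate, CC[Si](CC)(CC)OS(=O)(=O)C(F)(F)F; water, O
Why: Fujioka–Kita acetal cleavage, in which the silyl triflate opens the dioxolane to an oxocarbenium ion that collidine traps as a pyridinium salt and water then hydrolyses to the aldehyde without protic acid (so the β,γ-unsaturated aldehyde is not isomerised), while the same reagent silylates both hydroxyl groups.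

Step 10
Reactants: 20 methyl (2Z,5Z,9E)-2-(bromomethyl)-6-[({(2R)-3-chloro-2-methyl-2-[(triethylsilyl)oxy]propanoyl}oxy)methyl]-12-oxo-10-{[(triethylsilyl)oxy]methyl}dodeca-2,5,9-trienoate
Product: 23 [(3aR,5Z,9E,11aS)-10-(hydroxymethyl)-3-methylidene-2-oxo-2,3,3a,4,7,8,11,11a-octahydrocyclodeca[b]furan-6-yl]methyl (2R)-3-chloro-2-hydroxy-2-methylpropanoate, via hydroxy ester 21 (not isolated), via bis-silyl lactone 22 (not isolated)
Conditions: CrCl2 (20 mol %), C2-symmetric 1,8-bis(4-isopropyl-4,5-dihydrooxazol-2-yl)-3,6-diphenyl-9H-carbazole (24 mol %, enantiomer chosen for 21), iPr2NEt (40 mol %), Mn powder (3 equiv), Cp2ZrCl2 (1.3 equiv), THF, 25 °C, 20 added by syringe pump over 12 h (2 mM final); then HF·pyridine, pyridine, THF, 0 → 25 °C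
Reagents that add atoms: none
Why: Proposed new method: an enantioselective, macrocyclising chromium-catalysed 2-(alkoxycarbonyl)allylation of Nozaki–Hiyama–Kishi type followed in the same flask by lactonisation, in which divalent chromium inserts into the allylic C–Br bond, the trivalent allylchromium held by the chiral tridentate ligand adds through its γ-carbon C7 to the Re face of aldehyde C8 via a six-membered chair with both ends of the tether (C6 and C9) equatorial to give the 7,8-anti (7R,8S) alkoxide and the ten-membered carbocycle, Cp2ZrCl2 frees chromium for re-reduction by Mn, the alkoxide closes the γ-lactone with loss of methanol and buffered fluoride removes both silyl groups without the strong acid that would trigger transannular cyclisation of the 1,5-diene; the closest known reactions are the intermolecular chromium-catalysed enantioselective 2-(alkoxycarbonyl)allylation/lactonisation of aldehydes and the stoichiometric CrCl2 ring closure of ω-formyl allylic halides to ten-membered germacrane rings, which is anti-selective.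

**Compound list**

1 | prop-2-yn-1-ol | C#CCO | starting material
2 | 2-(2-bromoethyl)-1,3-dioxolane | BrCCC1OCCO1 | starting material
3 | allyl bromide (3-bromoprop-1-ene) | C=CCBr | starting material
4 | [2-(1,3-dioxolan-2-yl)ethyl]magnesium bromide | Br[Mg]CCC1OCCO1 | intermediate
5 | bromomagnesium (2Z)-3-(bromomagnesio)-2-[2-(1,3-dioxolan-2-yl)ethyl]prop-2-en-1-olate | Br[Mg]OC/C(CCC1OCCO1)=C\[Mg]Br | intermediate
6 | (2Z)-2-[2-(1,3-dioxolan-2-yl)ethyl]hexa-2,5-dien-1-ol | C=CC/C=C(/CCC1OCCO1)CO | intermediate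
7 | (2R)-3-bromo-2-hydroxy-2-methylpropanoic acid | OC(=O)[C@@](C)(O)CBr | starting material
8 | sodium (2S)-2-methyloxirane-2-carboxylate | [Na+].[O-]C(=O)[C@@]1(C)OC1 | intermediate
9 | (2R)-3-chloro-2-hydroxy-2-methylpropanoic acid | OC(=O)[C@@](C)(O)CCl | intermediate
10 | (2Z)-2-[2-(1,3-dioxolan-2-yl)ethyl]hexa-2,5-dien-1-yl (2R)-3-chloro-2-hydroxy-2-methylpropanoate | C=CC/C=C(/CCC1OCCO1)COC(=O)[C@@](C)(O)CCl | intermediate
11 | (2Z)-2-(3-oxopropyl)hexa-2,5-dien-1-yl (2R)-3-chloro-2-hydroxy-2-methylpropanoate | C=CC/C=C(/CCC=O)COC(=O)[C@@](C)(O)CCl | intermediate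
12 | [2-(1,3-dioxolan-2-yl)ethyl]triphenylphosphonium bromide | [Br-].C1COC(CC[P+](c2ccccc2)(c2ccccc2)c2ccccc2)O1 | starting material
13 | ethyl formate | CCOC=O | starting material
14 | [2-(1,3-dioxolan-2-yl)ethylidene]triphenyl-λ5-phosphane | C1COC(CC=P(c2ccccc2)(c2ccccc2)c2ccccc2)O1 | intermediate
15 | 3-(1,3-dioxolan-2-yl)-2-(triphenyl-λ5-phosphanylidene)propanal | O=CC(CC1OCCO1)=P(c1ccccc1)(c1ccccc1)c1ccccc1 | intermediate
16 | (2Z)-2-[(3E)-5-(1,3-dioxolan-2-yl)-4-formylpent-3-en-1-yl]hexa-2,5-dien-1-yl (2R)-3-chloro-2-hydroxy-2-methylpropanoate | O=C/C(CC1OCCO1)=C/CC/C(COC(=O)[C@@](C)(O)CCl)=C/CC=C | intermediate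
17 | (2Z)-2-[(3E)-5-(1,3-dioxolan-2-yl)-4-(hydroxymethyl)pent-3-en-1-yl]hexa-2,5-dien-1-yl (2R)-3-chloro-2-hydroxy-2-methylpropanoate | OC/C(CC1OCCO1)=C/CC/C(COC(=O)[C@@](C)(O)CCl)=C/CC=C | intermediate
18 | methyl 2-(bromomethyl)prop-2-enoate | C=C(CBr)C(=O)OC | starting material
19 | methyl (2Z,5Z,9E)-2-(bromomethyl)-6-({[(2R)-3-chloro-2-hydroxy-2-methylpropanoyl]oxy}methyl)-11-(1,3-dioxolan-2-yl)-10-(hydroxymethyl)undeca-2,5,9-trienoate | OC/C(CC1OCCO1)=C/CC/C(COC(=O)[C@@](C)(O)CCl)=C/C/C=C(\CBr)C(=O)OC | intermediate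
20 | methyl (2Z,5Z,9E)-2-(bromomethyl)-6-[({(2R)-3-chloro-2-methyl-2-[(triethylsilyl)oxy]propanoyl}oxy)methyl]-12-oxo-10-{[(triethylsilyl)oxy]methyl}dodeca-2,5,9-trienoate | O=CC/C(CO[Si](CC)(CC)CC)=C\CC/C(COC(=O)[C@@](C)(O[Si](CC)(CC)CC)CCl)=C/C/C=C(\CBr)C(=O)OC | intermediate
21 | methyl 2-[(1R,2S,4E,8Z)-8-[({(2R)-3-chloro-2-methyl-2-[(triethylsilyl)oxy]propanoyl}oxy)methyl]-2-hydroxy-4-{[(triethylsilyl)oxy]methyl}cyclodeca-4,8-dien-1-yl]prop-2-enoate (formed as its zirconium alkoxide) | O[C@H]1C/C(CO[Si](CC)(CC)CC)=C\CC/C(COC(=O)[C@@](C)(O[Si](CC)(CC)CC)CCl)=C/C[C@@H]1C(=C)C(=O)OC | intermediate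
22 | [(3aR,5Z,9E,11aS)-3-methylidene-2-oxo-10-{[(triethylsilyl)oxy]methyl}-2,3,3a,4,7,8,11,11a-octahydrocyclodeca[b]furan-6-yl]methyl (2R)-3-chloro-2-methyl-2-[(triethylsilyl)oxy]propanoate | C=C1C(=O)O[C@H]2C/C(CO[Si](CC)(CC)CC)=C\CC/C(COC(=O)[C@@](C)(O[Si](CC)(CC)CC)CCl)=C/C[C@H]12 | intermediate
23 | [(3aR,5Z,9E,11aS)-10-(hydroxymethyl)-3-methylidene-2-oxo-2,3,3a,4,7,8,11,11a-octahydrocyclodeca[b]furan-6-yl]methyl (2R)-3-chloro-2-hydroxy-2-methylpropanoate | C=C1C(=O)O[C@H]2C/C(CO)=C\CC/C(COC(=O)[C@@](C)(O)CCl)=C/C[C@H]12 | target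

**Step count**

Total: 10 steps. Longest linear sequence: 8 steps (1, 3, 4, 6, 7, 8, 9, 10); steps 2 and 5 are side branches.

**Steps most likely to fail, with fallbacks**

The ring closure in step 10 is the least secure. Acyclic 2-(alkoxycarbonyl)allylchromium reagents usually give the syn adduct, which here would be the cis-fused lactone, and catalyst control has to hold under high dilution. The fallback sets the C8 configuration by an invertive lactone closure instead of by acyl substitution; it sets out from 20 and comes back at 22. Compound 20 is cyclised with the other ligand enantiomer, as required for 8R, and Me3SiCl in place of Cp2ZrCl2, which caps the new alkoxide as the ten-membered (7R,8R) trimethylsilyl ether methyl ester F1 and so blocks lactonisation. Citric acid in MeOH at 0 °C removes only the trimethylsilyl group to give the (7R,8R) hydroxy ester F2, and MsCl/Et3N gives the C8 mesylate F3. Me3SnOH in 1,2-dichloroethane at 70 °C cleaves the unhindered methyl ester to the mesyloxy acid F4, whose carboxylate displaces the mesylate by SN2 (5-exo-tet, inversion at C8) to give the trans-fused 22; HF·pyridine as in step 10 then gives 23.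

In step 9 the silyl triflate/collidine pair has to cleave the dioxolane in the presence of the allylic bromide, which collidine can quaternise, and the β,γ-unsaturated aldehyde can slip into conjugation. The fallback changes the order of events so that the bromide never meets these reagents; it sets out from 17 and comes back at 20. Compound 17 is treated with TESOTf/2,4,6-collidine and then water to give (2Z)-2-[(3E)-6-oxo-4-{[(triethylsilyl)oxy]methyl}hex-3-en-1-yl]hexa-2,5-dien-1-yl (2R)-3-chloro-2-methyl-2-[(triethylsilyl)oxy]propanoate F5. The cross-metathesis with 18 (same ruthenium catalyst and benzoquinone) is then run on F5 as the last operation before ring closure and gives 20.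

In step 1 carbomagnesiation with a functionalised primary alkyl Grignard reagent is slower than with methyl or allyl reagents, and direct allylation of 5 competes with coupling of excess 4. The fallback replaces direct trapping by a cross-coupling; it sets out from 5 and comes back at 6. Compound 5 is quenched with iodine to give (2Z)-2-[2-(1,3-dioxolan-2-yl)ethyl]-3-iodoprop-2-en-1-ol F6, which is isolated and coupled with allyltributylstannane (Stille coupling, PdCl2(MeCN)2, DMF, 25 °C) with retention of the double-bond geometry to give 6.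

**Further compounds**

F1 | step 10 | methyl 2-[(1R,2R,4E,8Z)-8-[({(2R)-3-chloro-2-methyl-2-[(triethylsilyl)oxy]propanoyl}oxy)methyl]-4-{[(triethylsilyl)oxy]methyl}-2-[(trimethylsilyl)oxy]cyclodeca-4,8-dien-1-yl]prop-2-enoate | C[Si](C)(C)O[C@@H]1C/C(CO[Si](CC)(CC)CC)=C\CC/C(COC(=O)[C@@](C)(O[Si](CC)(CC)CC)CCl)=C/C[C@@H]1C(=C)C(=O)OC
F2 | step 10 | methyl 2-[(1R,2R,4E,8Z)-8-[({(2R)-3-chloro-2-methyl-2-[(triethylsilyl)oxy]propanoyl}oxy)methyl]-2-hydroxy-4-{[(triethylsilyl)oxy]methyl}cyclodeca-4,8-dien-1-yl]prop-2-enoate | O[C@@H]1C/C(CO[Si](CC)(CC)CC)=C\CC/C(COC(=O)[C@@](C)(O[Si](CC)(CC)CC)CCl)=C/C[C@@H]1C(=C)C(=O)OC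
F3 | step 10 | methyl 2-[(1R,2R,4E,8Z)-8-[({(2R)-3-chloro-2-methyl-2-[(triethylsilyl)oxy]propanoyl}oxy)methyl]-2-[(methanesulfonyl)oxy]-4-{[(triethylsilyl)oxy]methyl}cyclodeca-4,8-dien-1-yl]prop-2-enoate | CS(=O)(=O)O[C@@H]1C/C(CO[Si](CC)(CC)CC)=C\CC/C(COC(=O)[C@@](C)(O[Si](CC)(CC)CC)CCl)=C/C[C@@H]1C(=C)C(=O)OC
F4 | step 10 | 2-[(1R,2R,4E,8Z)-8-[({(2R)-3-chloro-2-methyl-2-[(triethylsilyl)oxy]propanoyl}oxy)methyl]-2-[(methanesulfonyl)oxy]-4-{[(triethylsilyl)oxy]methyl}cyclodeca-4,8-dien-1-yl]prop-2-enoic acid | CS(=O)(=O)O[C@@H]1C/C(CO[Si](CC)(CC)CC)=C\CC/C(COC(=O)[C@@](C)(O[Si](CC)(CC)CC)CCl)=C/C[C@@H]1C(=C)C(=O)O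
F5 | step 9 | (2Z)-2-[(3E)-6-oxo-4-{[(triethylsilyl)oxy]methyl}hex-3-en-1-yl]hexa-2,5-dien-1-yl (2R)-3-chloro-2-methyl-2-[(triethylsilyl)oxy]propanoate | O=CC/C(CO[Si](CC)(CC)CC)=C\CC/C(COC(=O)[C@@](C)(O[Si](CC)(CC)CC)CCl)=C/CC=C
F6 | step 1 | (2Z)-2-[2-(1,3-dioxolan-2-yl)ethyl]-3-iodoprop-2-en-1-ol | OC/C(CCC1OCCO1)=C\I
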